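I had no rate constants for these flasks, so I read one from the runs. The task was to rank four reagent charges by the target standing at the end.

in all of them: substrate 0.050 M
- ochre: reagent 0.96 equiv; run made earlier
- violet: reagent 1.5 equiv; run made earlier
- grey: reagent 2.7 equiv; run made earlier
- eta: reagent 0.800 equiv; time 15 min
- gamma: reagent 1.20 equiv; time 15 min
- beta: reagent 2.00 equiv; time 15 min
- epsilon: reagent 3.00 equiv; time 15 min

- ochre (time / min: target / %, substrate / %): 1.50: 21.4, 56.4; 3.00: 36.8, 46.0; 5.00: 45.2, 38.7; 6.00: 47.8, 34.7; 8.00: 51.7, 32.3
- violet (time / min: target / %, substrate / %): 1.50: 26.0, 42.5; 3.00: 41.1, 26.8; 5.00: 50.8, 19.9; 6.00: 52.4, 15.2; 8.00: 53.6, 12.2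
- grey (time / min: target / %, substrate / %): 0.667: 14.0, 40.3; 2.00: 31.3, 14.0; 4.00: 36.0, 3.1; 5.00: 35.5, 2.4; 8.00: 29.1, 1.0

(standard deviation of a reading: 1 percentage point)

- the analysis behind the earlier runs scatters by 1 percentage point, standard deviation
- "hardly changes" means that all values lie within two and a half points (for a concentration: within two and a half percent of the largest)
- a step back or a flat step of under half a point counts as no turn

* amount of target at the end, in percent of the substrate charged for eta, gamma, beta, epsilon, in this order
* the course of these numbers from the first flask to the last (hardly changes / falls all the way / rises all the way / falls, then rises / rises, then falls)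

I solved the two ends of the row apart. At the low end, the ochre run still held 32.3% of substrate at 8.00 min. The violet run, with more reagent, held 12.2% and gave 53.6% of target against 51.7%. So reagent paid at that end.

The high end showed the opposite. The highest target reading of the grey run was 36.0% at 4.00 min, but the next reading, 35.5%, lies within the scatter of 1 percentage point, so the height and time of the maximum stayed open. The last reading was 29.1% at 8.00 min. By 5.00 min it held 2.4% of substrate against 35.5% of target, so I read the later fall as plain loss of target.

I assumed that reagent destroys target. A reaction with a partner in excess looks first order, with a constant that scales with the partner; this is the pseudo-first-order case. I defined the tail constant λ as the logarithm of the ratio of two late target readings, divided by the time between them. The grey run gave λ = 0.0663 min⁻¹. That is a reading, and each point in it scatters by 1 point.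

Scaled by charge to the epsilon flask, λ became 0.0736 min⁻¹. I started from the highest grey reading and let target decay from 4.00 min to 15 min. That gave 16.0% for epsilon. So I expected a rise, then a fall.

The forecast gave 52%, 57%, 39% and 16%, a row that rises, then falls. Its ground was that substrate and target do not add up, and that “The final gap grows with reagent”.

The flasks gave 52.3%, 57.8%, 38.2% and 12.8%, so the row rises, then falls, and the forecast held.

substrate + reagent ⇌ intermediate A (K = 266 L mol⁻¹, k = 0.205 L mol⁻¹ s⁻¹); reagent + intermediate A → side product (k = 0.143 L mol⁻¹ s⁻¹); reagent + intermediate A ⇌ intermediate B (K = 9.21 L mol⁻¹, k = 0.0313 L mol⁻¹ s⁻¹); intermediate A → target (k = 0.0163 s⁻¹); intermediate B ⇌ intermediate C (K = 0.630, k = 0.00256 s⁻¹); reagent + target → over-reaction product (k = 0.0408 L mol⁻¹ s⁻¹); reagent ⇌ dormant form (K = 0.397, k = 0.00155 s⁻¹) My epsilon figure stood above the result. At 15.0 min the epsilon flask held 43.3% of over-reaction product, with reagent at 26.6% of its own charge. I then used the scaled λ once more, on the epsilon flask. From 24.9% of target at 7.50 min, it gave 14.3% at 15.0 min, and the flask held 12.8%.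

Readings and results were computed for an exercise; scatter was added.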